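A stirred tank at steady state cannot pile up over-reaction product: what target makes of it each minute must leave by the outlet in that same minute. One charge goes into two tanks and a closed flask, and the three are ranked by the share of target in target plus over-reaction product, the selectivity.

| flask | substrate | remark | time |
|---|---|---|---|
| dawn | 0.011 M | run made earlier |  |
| autumn | 0.015 M | run made earlier |  |
| midnight | 0.024 M | run made earlier |  |
| blue | 0.011 M | one stirred flow tank at steady state, fed with the mixture as stated, mean residence time 90.0 min |  |
| violet | 0.011 M | a closed flask charged with all of it at once and left for 30 min | 30 min |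
| red | 0.011 M | one stirred flow tank at steady state, fed with the mixture as stated, mean residence time 30 min |  |

| run | time / min | target / % | over-reaction product / % |
|---|---|---|---|
| dawn | 1.00 | 0.1 | 0 |
| dawn | 3.00 | 2.8 | 0.7 |
| dawn | 5.00 | 4.0 | 1.1 |
| dawn | 8.00 | 5.9 | 2.3 |
| dawn | 10.0 | 6.7 | 3.9 |
| dawn | 15.0 | 6.0 | 7.1 |
| dawn | 20.0 | 5.4 | 10.0 |
| autumn | 2.00 | 1.9 | 0 |
| autumn | 6.00 | 4.8 | 2.4 |
| autumn | 10.0 | 5.8 | 4.1 |
| autumn | 15.0 | 6.7 | 7.2 |
| autumn | 20.0 | 5.3 | 10.3 |
| autumn | 30.0 | 4.0 | 15.2 |
| autumn | 40.0 | 2.1 | 18.2 |
| midnight | 2.00 | 1.6 | 0.8 |
| midnight | 6.00 | 4.5 | 1.4 |
| midnight | 10.0 | 6.0 | 3.8 |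
| midnight | 15.0 | 6.3 | 6.7 |
| midnight | 20.0 | 5.6 | 10.2 |
| midnight | 30.0 | 3.5 | 14.8 |
| midnight | 40.0 | 2.5 | 18.6 |

(readings scatter by 0.3 percentage points)

- the stated concentrations are those of everything mixed, before any reaction; amounts are the same in each set-up
- the numbers in the tables scatter by 0.3 percentage points (one standard deviation)
- the earlier runs were made in a closed, stirred flask

- order of the set-ups by the share of target in all that became target or over-reaction product, at the outlet or at the end, highest first (blue / violet / red)
- share of target in all that became target or over-reaction product, at the outlet or at the end, blue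
- share of target in all that became target or over-reaction product, at the outlet or at the end, violet
- share of target in all that became target or over-reaction product, at the outlet or at the end, red

Does the loss of target depend on the charge? At 20.0 min the over-reaction product reads 10.0%, 10.3% and 10.2% of the charge in dawn, autumn and midnight, though midnight holds 2.18 times dawn's charge, so the step is taken as first order.

How fast is it? The rise of over-reaction product from 10.0 min to 20.0 min, divided by the target at 15.0 min and pooled over the runs, gives the burn constant of target 0.0984 /min, a reading.

What does that make of a tank? The balance gives [over-reaction product]/[target] = burn constant × residence time, a Damköhler number, and the share is 1/(1 + that number); a number of one is the even split, the zero of the scale. Blue stands at 8.86, giving 10.1%. Red, at 30.0 min, stands at 2.95, giving 25.3%.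

Violet is a closed flask, so it is read directly: the autumn and midnight readings at 30.0 min pool to 20.0%. This reckoning therefore puts red above violet and violet above blue.

The forecast uses 0.105 per minute where this reckoning has 0.0984 /min, and holds to the same tank rule “whatever the first step does”. It gives red > violet > blue, with blue 9.6% (8.8% to 10.5%), violet 20.2% (18.5% to 22%) and red 24.1% (22.5% to 26%).

The flasks give red > violet > blue: blue 9.91%, violet 20.5%, red 24.8%.

    substrate ⇌ intermediate A (K = 0.226, k = 0.158 /min)
    substrate ⇌ intermediate B (K = 13.1, k = 0.0749 /min)
    intermediate A → target (k = 0.0952 /min)
    target → over-reaction product (k = 0.101 /min)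

In violet at the end, intermediate B stood at 67.8% beside 11.0% substrate, 2.33% intermediate A and 3.87% target, while target went on to over-reaction product with a half-life of 6.9 min, shorter than the 30 min in the flask. In the red tank the outlet carried 27.4% substrate, 52.5% intermediate B and 3.70% target, and the share of 24.8% makes the over-reaction product there 11.2%; the burn constant, a reading, reckons 10.9% from that target over 30.0 min.

The earlier runs and the new flask were generated by integration with constants of no real substance, and the scatter is random.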